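**Plan** (germacrane numbering: ring C1–C10, C14 on C10, C15 on C4, C11–C13 the acrylate unit)

1. Retrosynthesis: cut the C8–O angelate bond first (with inversion at C8), then cut O–C6 and C11–C7 of the lactone together, which leaves 2-bromoacrylic acid and a ten-membered (2Z,4E,8E)-trienol; the carbocycle is then cut at C6=C7 (metathesis) and at C1=C10 and C4=C5 (two phosphonate olefinations).
2. Enabling feature: the lactone oxygen sits on C6, which is allylic to the ring double bond C4=C5. The array C7–C6(O)–C5=C4 at the junction of the γ-lactone and the cyclodecadiene ring is what a ring 1,3-diene C4=C5–C6=C7 gives on 1,2-carbo-oxygenation by an α-carboxyvinyl palladium species.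
3. Forward order: the chain is built from triethyl phosphonoacetate, acrolein and L-glutamic-acid-derived (S)-5-(hydroxymethyl)butyrolactone by two E-selective Horner–Wadsworth–Emmons reactions. The ten-membered ring is closed by metathesis while C8–O and C14 are tied as a lactone; reduction and silylation free the C8 carbinol; the γ-lactone ring is then annulated in one step; esterification and desilylation finish.
4. Stereochemistry: C8 comes from the chiral pool (S). C7 and C6 are set in the key step relative to C8 (hydroxyl-directed syn carbopalladation, then anti C–O closure). C8 is inverted in the Mitsunobu esterification. Alkene geometry comes from the olefinations (C1=C10, C4=C5), ring strain (C6=C7) and angelic acid.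

Key step: step 11

Assumption: the hydroxyl-directed carbopalladation is taken to place C11 trans to the C8 hydroxyl (the usual outcome for Z-cycloalkenols of medium ring size), so the route carries the 8-epi alcohol and corrects C8 in the esterification.

Step 1
Reactants: 1 triethyl phosphonoacetate; 2 3-bromo-1,1-dimethoxypropane
Product: 3 ethyl 2-(diethoxyphosphoryl)-5,5-dimethoxypentanoate
Conditions: NaH, DMF, 0 °C; then 2, NaI (cat.), 60 °C
Reagents that add atoms: none
Why: SN2 C-alkylation of the sodium phosphonoacetate carbanion by a primary bromide should install C3–C2–C1, with C1 masked as a dimethyl acetal.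

Step 2
Reactants: 3 ethyl 2-(diethoxyphosphoryl)-5,5-dimethoxypentanoate; 4 acrolein
Product: 5 ethyl (2E)-2-(3,3-dimethoxypropyl)penta-2,4-dienoate
Conditions: NaH, THF, 0 °C; then 4, −20 → 0 °C
Reagents that add atoms: none
Why: Horner–Wadsworth–Emmons olefination of the stabilised α-alkyl phosphonate should favour the E enoate (vinyl trans to CO2Et, hence C3 cis to C6 as needed at C4=C5); any minor Z isomer would be removed by chromatography.

Step 3
Reactants: 5 ethyl (2E)-2-(3,3-dimethoxypropyl)penta-2,4-dienoate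
Product: 6 ethyl (2E)-2-(3-oxopropyl)penta-2,4-dienoate
Conditions: 1 M aq. HCl, THF, rt
Reagents that add atoms: water (O)
Why: acid hydrolysis of the dimethyl acetal should unveil the C1 aldehyde while the dienoate ester stays inert.

Step 4
Reactants: 7 (5S)-5-(hydroxymethyl)oxolan-2-one
Product: 8 (2S)-5-oxooxolane-2-carbaldehyde
Conditions: Dess–Martin periodinane, CH2Cl2, rt; filtered and used crude
Reagents that add atoms: none
Why: Dess–Martin oxidation of the primary alcohol under neutral, non-aqueous conditions should give the aldehyde (future C7) without epimerising the adjacent C8 centre.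

Step 5
Reactants: 8 (2S)-5-oxooxolane-2-carbaldehyde
Product: 9 (5S)-5-ethenyloxolan-2-one
Conditions: Ph3PCH3Br, KN(SiMe3)2, THF, −78 → 0 °C
Reagents that add atoms: methyltriphenylphosphonium bromide (C[P+](c1ccccc1)(c1ccccc1)c1ccccc1.[Br-])
Why: Wittig methylenation with the non-stabilised ylide should be faster at the aldehyde than at the lactone carbonyl at low temperature (this aldehyde is a standard Wittig substrate) and should leave C8 untouched.

Step 6
Reactants: 9 (5S)-5-ethenyloxolan-2-one
Product: 11 diethyl [(5S)-5-ethenyl-2-oxooxolan-3-yl]phosphonate, via enol phosphate 10 (not isolated)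
Conditions: LiN(i-Pr)2 (1.1 equiv), THF, −78 °C; ClP(O)(OEt)2; then LiN(i-Pr)2 (2.2 equiv), −78 °C → rt; AcOH
Reagents that add atoms: diethyl chlorophosphate (CCOP(=O)(Cl)OCC)
Why: O-phosphorylation of the lactone enolate followed by the base-induced 1,3-phosphorus shift (vinyl phosphate to β-keto phosphonate rearrangement) should give the α-phosphono lactone; the epimer mixture at the phosphorus-bearing carbon is of no consequence.

Step 7
Reactants: 11 diethyl [(5S)-5-ethenyl-2-oxooxolan-3-yl]phosphonate; 6 ethyl (2E)-2-(3-oxopropyl)penta-2,4-dienoate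
Product: 12 ethyl (2E)-2-{(3E)-3-[(5S)-5-ethenyl-2-oxooxolan-3-ylidene]propyl}penta-2,4-dienoate
Conditions: KOt-Bu, THF, 0 °C; then 6 added slowly, 0 °C → rt
Reagents that add atoms: none
Why: Horner–Wadsworth–Emmons olefination of an α-phosphono-γ-butyrolactone with an aliphatic aldehyde should favour the more stable E alkylidene lactone (C2 cis to the ring CH2 C9), which fixes the C1=C10 geometry.

Step 8
Reactants: 12 ethyl (2E)-2-{(3E)-3-[(5S)-5-ethenyl-2-oxooxolan-3-ylidene]propyl}penta-2,4-dienoate
Product: 13 ethyl (1E,5E,7Z,9S)-11-oxo-10-oxabicyclo[7.2.1]dodeca-1,5,7-triene-5-carboxylate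
Conditions: second-generation Grubbs catalyst, (H2IMes)(PCy3)Cl2Ru=CHPh (10 mol%), 1,4-benzoquinone (cat.), toluene, 1 mM, 80 °C
Reagents that add atoms: none
Why: ring-closing metathesis between the C8 vinyl group and the diene terminus (loss of ethylene) is run at this stage because both trisubstituted alkenes are conjugated to carbonyl groups and so should not engage the ruthenium carbene (no six-membered closure onto C1=C10), while the strain of a trans alkene in a ten-membered ring that already holds two cis alkenes should secure Z at C6=C7.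

Step 9
Reactants: 13 ethyl (1E,5E,7Z,9S)-11-oxo-10-oxabicyclo[7.2.1]dodeca-1,5,7-triene-5-carboxylate
Product: 14 (1S,2Z,4E,8E)-5,9-bis(hydroxymethyl)cyclodeca-2,4,8-trien-1-ol
Conditions: i-Bu2AlH (6 equiv), CH2Cl2, −78 → 0 °C; aq. potassium sodium tartrate
Reagents that add atoms: none
Why: 1,2-reduction of the bridging lactone and of the conjugated ester by i-Bu2AlH should open the bridge and give the C8 carbinol and the two allylic primary alcohols (C14, C15) without touching C8 or the alkene geometry.

Step 10
Reactants: 14 (1S,2Z,4E,8E)-5,9-bis(hydroxymethyl)cyclodeca-2,4,8-trien-1-ol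
Product: 15 (1S,2Z,4E,8E)-5,9-bis({[tert-butyl(diphenyl)silyl]oxy}methyl)cyclodeca-2,4,8-trien-1-ol
Conditions: TBDPSCl (2.1 equiv), imidazole, CH2Cl2, 0 °C
Reagents that add atoms: tert-butyl(chloro)diphenylsilane (CC(C)(C)[Si](Cl)(c1ccccc1)c1ccccc1)
Why: the bulky silyl chloride should silylate the two primary allylic hydroxyls selectively and leave the hindered secondary C8 hydroxyl free for the key step.

Step 11
Reactants: 15 (1S,2Z,4E,8E)-5,9-bis({[tert-butyl(diphenyl)silyl]oxy}methyl)cyclodeca-2,4,8-trien-1-ol; 16 2-bromoacrylic acid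
Product: 17 (3aR,4S,6E,10E,11aR)-6,10-bis({[tert-butyl(diphenyl)silyl]oxy}methyl)-4-hydroxy-3-methylidene-3a,4,5,8,9,11a-hexahydrocyclodeca[b]furan-2(3H)-one
Conditions: Pd(OAc)2 (10 mol%), PPh3 (20 mol%), K2CO3 (2.5 equiv), n-Bu4NCl (1 equiv), DMF, 80 °C
Reagents that add atoms: none
Why: Zerovalent palladium inserts into the C–Br bond of the 2-bromoacrylate salt, the resulting α-carboxyvinyl palladium bromide adds syn across C6=C7 of the ring diene with the vinyl carbon on the terminus C7, palladium at C6 becomes a π-allyl over C4–C5–C6, and the tethered carboxylate attacks C6 and releases zerovalent palladium. The closest known reaction type is the Larock heteroannulation of 1,3-dienes by vinylic or aryl halides that carry an OH, NH or CO2H group, here with an α-haloacrylic acid to give an α-methylene-γ-butyrolactone. The one ring formed, the γ-lactone, closes by 5-exo attack of the carboxylate oxygen on the allyl terminus C6, since attack at C4 would need a seven-membered ring and a quaternary centre. C7 is controlled by the free C8 hydroxyl, which, with the carbinol hydrogen eclipsing the Z alkene (A1,3 strain), lies on the exposed peripheral face, binds palladium and should deliver the vinyl group to that face, giving the 7,8-trans relationship typical of hydroxyl-directed additions to medium-ring Z-cycloalkenols. C6 is controlled by chloride-promoted outer-sphere attack of the carboxylate on the allyl face opposite palladium, so that syn carbopalladation plus anti C–O formation amounts to anti addition across the Z C6=C7 bond and hence the trans ring fusion, which the flexible ten-membered ring can accommodate. The step needs site selectivity for the diene over the isolated C1=C10 alkene and for C7 over the fully substituted C4, secured by π-allyl formation and sterics, and retention of the C4=C5 geometry, secured because the allyl terminus C4 keeps its substituents in place.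

Step 12
Reactants: 17 the 8-epi lactone alcohol from step 11; 18 angelic acid
Product: 19 (3aR,4R,6E,10E,11aR)-6,10-bis({[tert-butyl(diphenyl)silyl]oxy}methyl)-3-methylidene-2-oxo-2,3,3a,4,5,8,9,11a-octahydrocyclodeca[b]furan-4-yl (2Z)-2-methylbut-2-enoate
Conditions: PPh3, diisopropyl azodicarboxylate, 18 (3 equiv each), toluene, 0 °C → rt
Reagents that add atoms: none
Why: Mitsunobu esterification should displace the C8 oxyphosphonium by angelate with inversion (SN2), giving the 8β ester cis to C11 under neutral conditions that preserve the Z angelate and the α-methylene lactone.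

Step 13
Reactants: 19 the bis-silyl angelate from step 12
Product: 20 CNP0182172.4, (3aR,4R,6E,10E,11aR)-6,10-bis(hydroxymethyl)-3-methylidene-2-oxo-2,3,3a,4,5,8,9,11a-octahydrocyclodeca[b]furan-4-yl (2Z)-2-methylbut-2-enoate
Conditions: HF·pyridine, pyridine, THF, 0 °C → rt
Reagents that add atoms: none
Why: fluoride cleavage of the two primary silyl ethers under mildly acidic conditions should free C14–OH and C15–OH without acyl migration, angelate isomerisation or conjugate addition to the methylene lactone.

**Compound list**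

1 | triethyl phosphonoacetate | CCOC(=O)CP(=O)(OCC)OCC | starting material
2 | 3-bromo-1,1-dimethoxypropane | COC(CCBr)OC | starting material
3 | ethyl 2-(diethoxyphosphoryl)-5,5-dimethoxypentanoate (racemic) | CCOC(=O)C(CCC(OC)OC)P(=O)(OCC)OCC | intermediate
4 | acrolein | C=CC=O | starting material
5 | ethyl (2E)-2-(3,3-dimethoxypropyl)penta-2,4-dienoate | CCOC(=O)/C(CCC(OC)OC)=C/C=C | intermediate
6 | ethyl (2E)-2-(3-oxopropyl)penta-2,4-dienoate | CCOC(=O)/C(CCC=O)=C/C=C | intermediate
7 | (5S)-5-(hydroxymethyl)oxolan-2-one | OC[C@@H]1CCC(=O)O1 | starting material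
8 | (2S)-5-oxooxolane-2-carbaldehyde | O=C[C@@H]1CCC(=O)O1 | intermediate
9 | (5S)-5-ethenyloxolan-2-one | C=C[C@@H]1CCC(=O)O1 | intermediate
10 | diethyl (5S)-5-ethenyl-4,5-dihydrofuran-2-yl phosphate | C=C[C@@H]1CC=C(OP(=O)(OCC)OCC)O1 | intermediate
11 | diethyl [(5S)-5-ethenyl-2-oxooxolan-3-yl]phosphonate (epimers at C3) | C=C[C@@H]1CC(P(=O)(OCC)OCC)C(=O)O1 | intermediate
12 | ethyl (2E)-2-{(3E)-3-[(5S)-5-ethenyl-2-oxooxolan-3-ylidene]propyl}penta-2,4-dienoate | C=C[C@@H]1C/C(=C\CC/C(C(=O)OCC)=C\C=C)C(=O)O1 | intermediate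
13 | ethyl (1E,5E,7Z,9S)-11-oxo-10-oxabicyclo[7.2.1]dodeca-1,5,7-triene-5-carboxylate | O=C1O[C@H]2C/C1=C\CC/C(C(=O)OCC)=C\C=C/2 | intermediate
14 | (1S,2Z,4E,8E)-5,9-bis(hydroxymethyl)cyclodeca-2,4,8-trien-1-ol | O[C@@H]1/C=C\C=C(\CO)CC/C=C(/CO)C1 | intermediate
15 | (1S,2Z,4E,8E)-5,9-bis({[tert-butyl(diphenyl)silyl]oxy}methyl)cyclodeca-2,4,8-trien-1-ol | O[C@@H]1/C=C\C=C(\CO[Si](c2ccccc2)(c2ccccc2)C(C)(C)C)CC/C=C(/CO[Si](c2ccccc2)(c2ccccc2)C(C)(C)C)C1 | intermediate
16 | 2-bromoacrylic acid | C=C(Br)C(=O)O | starting material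
17 | (3aR,4S,6E,10E,11aR)-6,10-bis({[tert-butyl(diphenyl)silyl]oxy}methyl)-4-hydroxy-3-methylidene-3a,4,5,8,9,11a-hexahydrocyclodeca[b]furan-2(3H)-one | C=C1C(=O)O[C@@H]2/C=C(/CO[Si](c3ccccc3)(c3ccccc3)C(C)(C)C)CC/C=C(/CO[Si](c3ccccc3)(c3ccccc3)C(C)(C)C)C[C@H](O)[C@@H]12 | intermediate
18 | angelic acid, (2Z)-2-methylbut-2-enoic acid | C/C=C(/C)C(=O)O | starting material
19 | (3aR,4R,6E,10E,11aR)-6,10-bis({[tert-butyl(diphenyl)silyl]oxy}methyl)-3-methylidene-2-oxo-2,3,3a,4,5,8,9,11a-octahydrocyclodeca[b]furan-4-yl (2Z)-2-methylbut-2-enoate | C=C1C(=O)O[C@@H]2/C=C(/CO[Si](c3ccccc3)(c3ccccc3)C(C)(C)C)CC/C=C(/CO[Si](c3ccccc3)(c3ccccc3)C(C)(C)C)C[C@@H](OC(=O)/C(C)=C\C)[C@@H]12 | intermediate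
20 | CNP0182172.4, (3aR,4R,6E,10E,11aR)-6,10-bis(hydroxymethyl)-3-methylidene-2-oxo-2,3,3a,4,5,8,9,11a-octahydrocyclodeca[b]furan-4-yl (2Z)-2-methylbut-2-enoate | C=C1C(=O)O[C@@H]2/C=C(/CO)CC/C=C(/CO)C[C@@H](OC(=O)/C(C)=C\C)[C@@H]12 | target

**Step count**

Total: 13 steps. Longest linear sequence: 10 steps (steps 1–3, then 7–13; the branch of steps 4–6 reaches the junction in the same number of steps).

**Steps most likely to fail**

Step 8 (ring-closing metathesis). Intermolecular metathesis (oligomer formation) may outrun closure of the strained, lactone-bridged ten-membered ring, or the ring may close to the E isomer. Fallback: close the ring at C7–C8 by an intramolecular Nozaki–Hiyama–Kishi reaction; the sequence sets out from 3 and comes back to the route at 13. Ethyl (Z)-3-iodoacrylate would be reduced (i-Bu2AlH, CH2Cl2, −78 °C) to (Z)-3-iodoacrolein F1, used cold in the Horner–Wadsworth–Emmons reaction with the sodium salt of 3 to give ethyl (2E,4Z)-2-(3,3-dimethoxypropyl)-5-iodopenta-2,4-dienoate F2. Acid hydrolysis should give ethyl (2E,4Z)-5-iodo-2-(3-oxopropyl)penta-2,4-dienoate F3. Alkylation of 1 with 2-bromo-1,1-dimethoxyethane (NaH, DMF) should give ethyl 2-(diethoxyphosphoryl)-4,4-dimethoxybutanoate F4, and its olefination with F3 ethyl (2E,4Z)-2-[(3E)-4-(ethoxycarbonyl)-6,6-dimethoxyhex-3-en-1-yl]-5-iodopenta-2,4-dienoate F5. Mild acetal hydrolysis should give ethyl (2E,4Z)-2-[(3E)-4-(ethoxycarbonyl)-6-oxohex-3-en-1-yl]-5-iodopenta-2,4-dienoate F6. Cyclisation of F6 with CrCl2 and catalytic NiCl2 in the presence of a chiral sulfonamide ligand at high dilution should give diethyl (1E,3Z,5S,7E)-5-hydroxycyclodeca-1,3,7-triene-1,7-dicarboxylate F7, which should lactonise onto the neighbouring ethyl ester (pyridinium p-toluenesulfonate, toluene) to 13.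

Step 11 (key annulation). The carbopalladation may show poor facial selectivity, the C–O bond may form by inner-sphere (syn) delivery and give the cis-fused lactone, palladium may oxidise the C8 carbinol, or the product methylene may undergo a second vinylation. Fallback: an oxidative radical lactone annulation followed by methylenation; it sets out from 15 and comes back at 17. Treatment of 15 with potassium ethyl malonate, Mn(OAc)3·2H2O and Cu(OAc)2 in AcOH at 60 °C should add the malonyl radical to C7 and close the carboxylic acid on the oxidised allyl unit at C6, giving the 11-(ethoxycarbonyl) lactone (ethyl 2-oxo-3-carboxylate analogue of 17, exocyclic methylene replaced by H and CO2Et) F8. Saponification (LiOH, THF/H2O, then acid) should give the 11-carboxy lactone F9. Decarboxylative methylenation (aq. formaldehyde, Et2NH, then NaOAc/AcOH, heat) should then give 17.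

Step 12 (Mitsunobu esterification). Elimination toward C8=C9 (conjugated with C1=C10) may compete with substitution at the hindered secondary carbinol, and the angelate may isomerise to the tiglate. Fallback: invert C8 by oxidation and reduction and esterify with retention; it sets out from 17 and comes back at 19. Dess–Martin oxidation of 17 should give the C8 ketone (8-oxo analogue of 17) F10. Luche reduction (NaBH4, CeCl3·7H2O, MeOH, −78 °C) should deliver hydride to the carbonyl face remote from the C7–C11 bond and give the 8β alcohol (C8 epimer of 17) F11. Yamaguchi esterification (18, 2,4,6-trichlorobenzoyl chloride, Et3N, then 4-dimethylaminopyridine, toluene) should then give 19.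

**Further compounds**

F1 | step 8 | (Z)-3-iodoacrolein | O=C/C=C\I
F2 | step 8 | ethyl (2E,4Z)-2-(3,3-dimethoxypropyl)-5-iodopenta-2,4-dienoate | CCOC(=O)/C(CCC(OC)OC)=C/C=C\I
F3 | step 8 | ethyl (2E,4Z)-5-iodo-2-(3-oxopropyl)penta-2,4-dienoate | CCOC(=O)/C(CCC=O)=C/C=C\I
F4 | step 8 | ethyl 2-(diethoxyphosphoryl)-4,4-dimethoxybutanoate (racemic) | CCOC(=O)C(CC(OC)OC)P(=O)(OCC)OCC
F5 | step 8 | ethyl (2E,4Z)-2-[(3E)-4-(ethoxycarbonyl)-6,6-dimethoxyhex-3-en-1-yl]-5-iodopenta-2,4-dienoate | COC(OC)C/C(C(=O)OCC)=C\CC/C(C(=O)OCC)=C\C=C/I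
F6 | step 8 | ethyl (2E,4Z)-2-[(3E)-4-(ethoxycarbonyl)-6-oxohex-3-en-1-yl]-5-iodopenta-2,4-dienoate | O=CC/C(C(=O)OCC)=C\CC/C(C(=O)OCC)=C\C=C/I
F7 | step 8 | diethyl (1E,3Z,5S,7E)-5-hydroxycyclodeca-1,3,7-triene-1,7-dicarboxylate | O[C@@H]1/C=C\C=C(\C(=O)OCC)CC/C=C(/C(=O)OCC)C1
F8 | step 11 | 11-(ethoxycarbonyl) lactone: ethyl (3aR,4S,6E,10E,11aR)-6,10-bis({[tert-butyl(diphenyl)silyl]oxy}methyl)-4-hydroxy-2-oxo-2,3,3a,4,5,8,9,11a-octahydrocyclodeca[b]furan-3-carboxylate (epimers at C3) | CCOC(=O)C1C(=O)O[C@@H]2/C=C(/CO[Si](c3ccccc3)(c3ccccc3)C(C)(C)C)CC/C=C(/CO[Si](c3ccccc3)(c3ccccc3)C(C)(C)C)C[C@H](O)[C@@H]12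
F9 | step 11 | 11-carboxy lactone: (3aR,4S,6E,10E,11aR)-6,10-bis({[tert-butyl(diphenyl)silyl]oxy}methyl)-4-hydroxy-2-oxo-2,3,3a,4,5,8,9,11a-octahydrocyclodeca[b]furan-3-carboxylic acid (epimers at C3) | OC(=O)C1C(=O)O[C@@H]2/C=C(/CO[Si](c3ccccc3)(c3ccccc3)C(C)(C)C)CC/C=C(/CO[Si](c3ccccc3)(c3ccccc3)C(C)(C)C)C[C@H](O)[C@@H]12
F10 | step 12 | C8 ketone: (3aS,6E,10E,11aR)-6,10-bis({[tert-butyl(diphenyl)silyl]oxy}methyl)-3-methylidene-3,3a,5,8,9,11a-hexahydrocyclodeca[b]furan-2,4-dione | C=C1C(=O)O[C@@H]2/C=C(/CO[Si](c3ccccc3)(c3ccccc3)C(C)(C)C)CC/C=C(/CO[Si](c3ccccc3)(c3ccccc3)C(C)(C)C)CC(=O)[C@@H]12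
F11 | step 12 | 8β alcohol: (3aR,4R,6E,10E,11aR)-6,10-bis({[tert-butyl(diphenyl)silyl]oxy}methyl)-4-hydroxy-3-methylidene-3a,4,5,8,9,11a-hexahydrocyclodeca[b]furan-2(3H)-one | C=C1C(=O)O[C@@H]2/C=C(/CO[Si](c3ccccc3)(c3ccccc3)C(C)(C)C)CC/C=C(/CO[Si](c3ccccc3)(c3ccccc3)C(C)(C)C)C[C@@H](O)[C@@H]12
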